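## Retrosynthetic overview

1. Target 7 (threo, 7S,8S) ⇒ C7 carbinol by Felkin–Anh reduction of the (S)-α-aryloxy ketone 6, so C8 controls C7.
2. Ketone 6 ⇒ C7–C8 bond by a carbene-catalysed enantioselective Markovnikov hydroacylation of aryl vinyl ether 3 with 3,4,5-trimethoxybenzaldehyde 4; this sets C8.
3. Vinyl ether 3 ⇒ O-vinylation of methyl vanillate 1 with vinyl acetate 2.
4. No ring is formed: both benzene rings are bought intact, in 1 and 4.

Assumptions: C7 is the carbinol carbon and C8 the aryloxy-bearing carbon. The (5aS,10bR) triazolium antipode is taken to give the (S)-ketone; if the first run shows the opposite sense, its (5aR,10bS) antipode is used and nothing else changes.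

## Route

Step 1
Reactants: 1 methyl vanillate (methyl 4-hydroxy-3-methoxybenzoate); 2 vinyl acetate
Product: 3 methyl 3-methoxy-4-(vinyloxy)benzoate
Conditions: [Ir(cod)Cl]2 (1 mol%), Na2CO3 (0.6 equiv), 2 (2 equiv), toluene, 100 °C
Reagents that add atoms: none
Why: Iridium-catalysed transfer vinylation of a phenol (O-vinylation with vinyl acetate: aryloxide addition to the Ir-bound vinyl ester, then β-acetoxy elimination); the carbonate buffers the acetic acid so the vinyl ether and the methyl ester survive, and no stereocentre is formed.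

Step 2
Reactants: 3 methyl 3-methoxy-4-(vinyloxy)benzoate; 4 3,4,5-trimethoxybenzaldehyde
Product: 6 methyl 3-methoxy-4-{[(2S)-1-oxo-1-(3,4,5-trimethoxyphenyl)propan-2-yl]oxy}benzoate, via Breslow enaminol 5 (not isolated)
Conditions: (5aS,10bR)-N-mesityl aminoindanol-triazolium BF4 (10 mol%), K3PO4 (10 mol%), 4 (2 equiv), 4 Å MS, 1,4-dioxane (1 M), 50 °C
Reagents that add atoms: none
Why: Proposed new method: the triazolylidene adds to 4 to give Breslow enaminol 5, whose enol O–H proton passes to the nucleophilic CH2 terminus of the vinyl ether while its nucleophilic carbon bonds to the oxygen-stabilised (oxocarbenium-like) internal carbon in an asynchronous ene-type transition state, so the addition is Markovnikov and C8 is created in the C–C bond-forming event; the indane wall leaves one face of the enaminol open and keeps the aryloxy group away from the N-mesityl group, so one enantioface of the vinyl ether reacts to give 8S, and the carbene is then expelled to give the ketone; the closest known reaction type is NHC-catalysed hydroacylation (intramolecular on enol ethers and unactivated alkenes, intermolecular on cyclopropenes and styrenes), and the intermolecular enantioselective version on an aryl vinyl ether has not been shown.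

Step 3
Reactants: 6 methyl 3-methoxy-4-{[(2S)-1-oxo-1-(3,4,5-trimethoxyphenyl)propan-2-yl]oxy}benzoate
Product: 7 methyl 4-{[(1S,2S)-1-hydroxy-1-(3,4,5-trimethoxyphenyl)propan-2-yl]oxy}-3-methoxybenzoate
Conditions: K-Selectride (1.2 equiv), 18-crown-6 (1.3 equiv), THF, −78 °C; then sat. aq. NH4Cl
Reagents that add atoms: none
Why: Felkin–Anh (polar, non-chelation) ketone reduction: with K+ held by the crown ether no chelate forms, the C8–OAr bond lies anti to the incoming bulky hydride, which passes C8–H and not C8–CH3, giving the 7S carbinol (threo, 7S,8S); the methyl ester is inert to the borohydride at −78 °C and C8 is not touched.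

## Compound list

1 | methyl vanillate (methyl 4-hydroxy-3-methoxybenzoate) | COC(=O)c1ccc(O)c(OC)c1 | starting material
2 | vinyl acetate | CC(=O)OC=C | starting material
3 | methyl 3-methoxy-4-(vinyloxy)benzoate | COC(=O)c1ccc(OC=C)c(OC)c1 | intermediate
4 | 3,4,5-trimethoxybenzaldehyde | COc1cc(C=O)cc(OC)c1OC | starting material
5 | Breslow enaminol (adduct of 4 on the carbene carbon of the (5aS,10bR)-N-mesityl triazolylidene; not isolated) | COc1cc(cc(OC)c1OC)C(O)=C1N(c2c(C)cc(C)cc2C)N=C2CO[C@H]3Cc4ccccc4[C@H]3N12 | intermediate
6 | methyl 3-methoxy-4-{[(2S)-1-oxo-1-(3,4,5-trimethoxyphenyl)propan-2-yl]oxy}benzoate | COC(=O)c1ccc(O[C@@H](C)C(=O)c2cc(OC)c(OC)c(OC)c2)c(OC)c1 | intermediate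
7 | methyl 4-{[(1S,2S)-1-hydroxy-1-(3,4,5-trimethoxyphenyl)propan-2-yl]oxy}-3-methoxybenzoate | COC(=O)c1ccc(O[C@@H](C)[C@@H](O)c2cc(OC)c(OC)c(OC)c2)c(OC)c1 | target

## Step count

Total steps: 3. Longest linear sequence: 3 (1 → 3 → 6 → 7); aldehyde 4 enters at step 2.

## Steps most likely to fail

**Step 2 (the proposed new hydroacylation).** The risks are low reactivity of the electron-rich vinyl ether towards the Breslow enaminol, diversion of 4 into its (reversible) benzoin, and erosion of ee at the α-aryloxy ketone centre under base. The fallback uses known chemistry, sets out from 4 and comes back at 6. Aldehyde 4 and acetaldehyde are joined by a thiamine-diphosphate-dependent benzaldehyde lyase (ThDP, MgSO4, phosphate buffer pH 8 with DMSO, 30 °C) to give (2R)-2-hydroxy-1-(3,4,5-trimethoxyphenyl)propan-1-one F1. Mitsunobu etherification of F1 with phenol 1 (PPh3, DIAD, THF, 0 °C) then inverts C8 and gives 6. In this case step 1 is not needed.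

**Step 3 (threo-selective reduction).** The risk is residual chelation through the guaiacyl oxygens, which would give erythro material and a poor diastereomer ratio. The fallback sets out from 6 and comes back at 7, and it uses chelation control on purpose. Zn(BH4)2 (Et2O, −20 °C) reduces 6 to the erythro alcohol methyl 4-{[(1R,2S)-1-hydroxy-1-(3,4,5-trimethoxyphenyl)propan-2-yl]oxy}-3-methoxybenzoate F2. Mitsunobu inversion at C7 (4-nitrobenzoic acid, PPh3, DIAD, THF, 0 °C) gives methyl 3-methoxy-4-{[(1S,2S)-1-[(4-nitrobenzoyl)oxy]-1-(3,4,5-trimethoxyphenyl)propan-2-yl]oxy}benzoate F3. Methanolysis (K2CO3, MeOH, 0 °C) then gives 7; the methyl benzoate is unchanged because exchange with methoxide is degenerate.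

**Step 1 (O-vinylation).** The risks are incomplete transfer and acetal formation from the vinyl ether. The fallback sets out from 1 and comes back at 3. Phenol 1 is alkylated with 1,2-dibromoethane (K2CO3, MeCN, 80 °C) to methyl 4-(2-bromoethoxy)-3-methoxybenzoate F4. E2 elimination (KOtBu, THF, 0 °C) then gives 3.

## Further compounds

F1 | step 2 | (2R)-2-hydroxy-1-(3,4,5-trimethoxyphenyl)propan-1-one | C[C@@H](O)C(=O)c1cc(OC)c(OC)c(OC)c1
F2 | step 3 | methyl 4-{[(1R,2S)-1-hydroxy-1-(3,4,5-trimethoxyphenyl)propan-2-yl]oxy}-3-methoxybenzoate | COC(=O)c1ccc(O[C@@H](C)[C@H](O)c2cc(OC)c(OC)c(OC)c2)c(OC)c1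
F3 | step 3 | methyl 3-methoxy-4-{[(1S,2S)-1-[(4-nitrobenzoyl)oxy]-1-(3,4,5-trimethoxyphenyl)propan-2-yl]oxy}benzoate | COC(=O)c1ccc(O[C@@H](C)[C@@H](OC(=O)c2ccc(cc2)[N+](=O)[O-])c2cc(OC)c(OC)c(OC)c2)c(OC)c1
F4 | step 1 | methyl 4-(2-bromoethoxy)-3-methoxybenzoate | COC(=O)c1ccc(OCCBr)c(OC)c1
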